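**Retrosynthetic overview**
1. The target comes from fourfold O-debenzylation (last step) of the tetra-O-benzyl 8-benzylflavone.
2. That flavone comes from one new step, an acid-catalysed cycloisomerisation of an aryl ynone whose ortho oxygen carries the 4-(benzyloxy)benzyl group. It makes O1–C2 (pyranone ring) and C8–CH2Ar together, and the oxygen that bears the migrating group fixes 8- over 6-substitution.
3. The ynone comes from a lithium aryl acetylide and a 2,4,6-trialkoxybenzaldehyde (C3–C4 bond), followed by oxidation.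
4. The aldehyde comes from phloroglucinaldehyde (two OBn, then 4-(benzyloxy)benzyl chloride). The alkyne comes from O-benzylisovanillin by one-carbon homologation.
5. Ring order: the three benzene rings are bought. The only ring formed is the pyranone C ring, in step 6.

Assumption: the target has no stereocentre or other stereogenic element. It is a single achiral compound, so the "single enantiomer" requirement is met by default.

**Step 1**
Reactants: 1 2,4,6-trihydroxybenzaldehyde
Product: 2 2,4-bis(benzyloxy)-6-hydroxybenzaldehyde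
Conditions: BnBr (2.1 equiv), K2CO3 (2.2 equiv), DMF, 0 °C to rt, 16 h
Reagents that add atoms: benzyl bromide, BrCc1ccccc1
Why: Williamson ether synthesis; after two alkylations the last ortho OH is held in a strong hydrogen bond to the CHO and is much less nucleophilic, so 2.1 equiv of halide stops at the dibenzyl ether (no stereocentre).

**Step 2**
Reactants: 2 2,4-bis(benzyloxy)-6-hydroxybenzaldehyde; 3 4-(benzyloxy)benzyl chloride
Product: 4 2,4-bis(benzyloxy)-6-{[4-(benzyloxy)phenyl]methoxy}benzaldehyde
Conditions: K2CO3 (2 equiv), n-Bu4NI (10 mol %), DMF, 60 °C, 6 h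
Reagents that add atoms: none
Why: Williamson ether synthesis under iodide catalysis and gentle heating alkylates the remaining chelated phenol, which places the future migrating group on exactly the oxygen that becomes O1.

**Step 3**
Reactants: 5 3-(benzyloxy)-4-methoxybenzaldehyde
Product: 6 2-(benzyloxy)-4-ethynyl-1-methoxybenzene
Conditions: Ohira-Bestmann reagent (1.3 equiv), K2CO3 (2 equiv), MeOH/THF, rt, 12 h
Reagents that add atoms: dimethyl (1-diazo-2-oxopropyl)phosphonate, COP(=O)(OC)C(=[N+]=[N-])C(C)=O
Why: Seyferth-Gilbert homologation (Ohira-Bestmann variant) converts a non-enolisable aryl aldehyde into the terminal alkyne under mild base that leaves both aryl ethers untouched.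

**Step 4**
Reactants: 6 2-(benzyloxy)-4-ethynyl-1-methoxybenzene; 4 2,4-bis(benzyloxy)-6-{[4-(benzyloxy)phenyl]methoxy}benzaldehyde
Product: 9 (±)-1-(2,4-bis(benzyloxy)-6-{[4-(benzyloxy)phenyl]methoxy}phenyl)-3-[3-(benzyloxy)-4-methoxyphenyl]prop-2-yn-1-ol, via lithium [3-(benzyloxy)-4-methoxyphenyl]acetylide 7 (not isolated), via lithium alkoxide of the propargylic alcohol 8 (not isolated)
Conditions: 6 (1.2 equiv), n-BuLi (1.15 equiv), THF, −78 °C, 30 min; then 4, −78 to 0 °C; H2O quench
Reagents that add atoms: none
Why: 1,2-addition of a lithium acetylide to a non-enolisable aldehyde; the carbinol centre forms as the racemate, which does not matter because step 5 erases it.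

**Step 5**
Reactants: 9 (±)-propargylic alcohol
Product: 10 1-(2,4-bis(benzyloxy)-6-{[4-(benzyloxy)phenyl]methoxy}phenyl)-3-[3-(benzyloxy)-4-methoxyphenyl]prop-2-yn-1-one
Conditions: activated MnO2 (15 equiv), CH2Cl2, rt, 3 h
Reagents that add atoms: none
Why: MnO2 oxidation of a doubly activated (benzylic and propargylic) alcohol is fast and neutral, so the acid-labile carbinol does not ionise and all ethers survive.

**Step 6**
Reactants: 10 aryl ynone
Product: 14 5,7-bis(benzyloxy)-8-[4-(benzyloxy)benzyl]-2-[3-(benzyloxy)-4-methoxyphenyl]-4H-chromen-4-one, via 5,7-bis(benzyloxy)-1-[4-(benzyloxy)benzyl]-2-[3-(benzyloxy)-4-methoxyphenyl]-4-oxo-4H-chromen-1-ium triflimide 11 (not isolated), via 5,7-bis(benzyloxy)-2-[3-(benzyloxy)-4-methoxyphenyl]-4H-chromen-4-one 12 (not isolated), via [4-(benzyloxy)phenyl]methylium triflimide 13 (not isolated)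
Conditions: HNTf2 (5 mol %), dry CH2Cl2/(CF3)2CHOH 9:1, −20 to 0 °C, 10 added over 2 h (final 0.01 M), Ar; then aq NaHCO3
Reagents that add atoms: none
Why: Proposed new method: Brønsted-acid-catalysed cycloisomerisation of an o-(p-alkoxybenzyloxy)aryl ynone with O-to-C8 benzyl transposition. Protonation of the ynone C=O lets the ortho ether oxygen add 6-endo-dig to the alkyne carbon that the 4-methoxyaryl group stabilises as a cation, and C3 takes up the proton to give oxonium 11. The only fast exit from 11 is SN1 loss of the p-alkoxy-stabilised cation 13, because the rival oxonium formed through the plain OBn oxygen forms reversibly and ionises orders of magnitude more slowly. The contact ion pair 12/13, kept together by the non-coordinating NTf2 anion, the mostly CH2Cl2 medium and the low standing concentration of 10, collapses by Friedel-Crafts attack at the neighbouring C8, which is also the intrinsically most nucleophilic carbon of 5,7-dialkoxyflavones, and loss of H+ returns the catalyst. If ionisation instead comes before ring closure, the freed phenol directs the cation to its own less hindered ortho carbon and is the only oxygen able to close the ring, so both timings give the 8-isomer in a pure isomerisation. The closest known reaction types are the TfOH-promoted 6-endo cyclisation of o-alkynoylphenols, the electrophile-induced cyclisation of o-alkoxyaryl ynones with loss of the O-alkyl group, the Pt/Au-catalysed carboalkoxylation of o-alkynylaryl benzyl ethers (O-to-C3 1,3-shift) and the acid-mediated ortho O-to-C rearrangement of aryl benzyl ethers.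

**Step 7**
Reactants: 14 tetra-O-benzyl 8-benzylflavone
Product: 15 5,7-dihydroxy-2-(3-hydroxy-4-methoxyphenyl)-8-(4-hydroxybenzyl)-4H-chromen-4-one (target)
Conditions: H2 (1 atm), 10 % Pd/C, THF/MeOH 1:1, rt, stopped at full conversion
Reagents that add atoms: none
Why: Catalytic hydrogenolysis cleaves the four aryl benzyl ethers, while the diarylmethane C–C bond, the aryl methyl ether and the conjugated flavone C2=C3 bond are inert at 1 atm and rt (no stereocentre to set).

**Compound list**
1 | 2,4,6-trihydroxybenzaldehyde | O=Cc1c(O)cc(O)cc1O | starting material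
2 | 2,4-bis(benzyloxy)-6-hydroxybenzaldehyde | O=Cc1c(O)cc(OCc2ccccc2)cc1OCc1ccccc1 | intermediate
3 | 4-(benzyloxy)benzyl chloride | ClCc1ccc(OCc2ccccc2)cc1 | starting material
4 | 2,4-bis(benzyloxy)-6-{[4-(benzyloxy)phenyl]methoxy}benzaldehyde | O=Cc1c(OCc2ccc(OCc3ccccc3)cc2)cc(OCc2ccccc2)cc1OCc1ccccc1 | intermediate
5 | 3-(benzyloxy)-4-methoxybenzaldehyde | COc1ccc(C=O)cc1OCc1ccccc1 | starting material
6 | 2-(benzyloxy)-4-ethynyl-1-methoxybenzene | COc1ccc(C#C)cc1OCc1ccccc1 | intermediate
7 | lithium [3-(benzyloxy)-4-methoxyphenyl]acetylide | [Li]C#Cc1ccc(OC)c(OCc2ccccc2)c1 | intermediate (not isolated)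
8 | lithium alkoxide of 9 (racemic) | COc1ccc(C#CC(O[Li])c2c(OCc3ccc(OCc4ccccc4)cc3)cc(OCc3ccccc3)cc2OCc2ccccc2)cc1OCc1ccccc1 | intermediate (not isolated)
9 | (±)-1-(2,4-bis(benzyloxy)-6-{[4-(benzyloxy)phenyl]methoxy}phenyl)-3-[3-(benzyloxy)-4-methoxyphenyl]prop-2-yn-1-ol (racemic) | COc1ccc(C#CC(O)c2c(OCc3ccc(OCc4ccccc4)cc3)cc(OCc3ccccc3)cc2OCc2ccccc2)cc1OCc1ccccc1 | intermediate
10 | 1-(2,4-bis(benzyloxy)-6-{[4-(benzyloxy)phenyl]methoxy}phenyl)-3-[3-(benzyloxy)-4-methoxyphenyl]prop-2-yn-1-one | COc1ccc(C#CC(=O)c2c(OCc3ccc(OCc4ccccc4)cc3)cc(OCc3ccccc3)cc2OCc2ccccc2)cc1OCc1ccccc1 | intermediate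
11 | 5,7-bis(benzyloxy)-1-[4-(benzyloxy)benzyl]-2-[3-(benzyloxy)-4-methoxyphenyl]-4-oxo-4H-chromen-1-ium triflimide | COc1ccc(C2=CC(=O)c3c(OCc4ccccc4)cc(OCc4ccccc4)cc3[O+]2Cc2ccc(OCc3ccccc3)cc2)cc1OCc1ccccc1.O=S(=O)(C(F)(F)F)[N-]S(=O)(=O)C(F)(F)F | intermediate (not isolated)
12 | 5,7-bis(benzyloxy)-2-[3-(benzyloxy)-4-methoxyphenyl]-4H-chromen-4-one | COc1ccc(-c2cc(=O)c3c(OCc4ccccc4)cc(OCc4ccccc4)cc3o2)cc1OCc1ccccc1 | intermediate (not isolated)
13 | [4-(benzyloxy)phenyl]methylium triflimide | [CH2+]c1ccc(OCc2ccccc2)cc1.O=S(=O)(C(F)(F)F)[N-]S(=O)(=O)C(F)(F)F | intermediate (not isolated)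
14 | 5,7-bis(benzyloxy)-8-[4-(benzyloxy)benzyl]-2-[3-(benzyloxy)-4-methoxyphenyl]-4H-chromen-4-one | COc1ccc(-c2cc(=O)c3c(OCc4ccccc4)cc(OCc4ccccc4)c(Cc4ccc(OCc5ccccc5)cc4)c3o2)cc1OCc1ccccc1 | intermediate
15 | 5,7-dihydroxy-2-(3-hydroxy-4-methoxyphenyl)-8-(4-hydroxybenzyl)-4H-chromen-4-one | COc1ccc(-c2cc(=O)c3c(O)cc(O)c(Cc4ccc(O)cc4)c3o2)cc1O | target

**Total step count:** 7. **Longest linear sequence:** 6 (steps 1, 2, 4, 5, 6, 7, from 1).

**Three steps most likely to fail**

Step 6 is the new step. The cation may escape to C6, to C3 or to unreacted 10, or the ring may close through the plain OBn oxygen. The fallback uses known chemistry, sets out from 10 and comes back at 14. Compound 10 is treated with TfOH (20 mol %) and 1,3-dimethoxybenzene (5 equiv) in CH2Cl2 at 0 °C. This cleaves the p-alkoxybenzyl ether with the arene as cation trap and gives 1-[2,4-bis(benzyloxy)-6-hydroxyphenyl]-3-[3-(benzyloxy)-4-methoxyphenyl]prop-2-yn-1-one F1. Under the same acid F1 closes 6-endo to flavone 12, which is now isolated. NIS (1.1 equiv) with catalytic TFA in MeCN at rt iodinates 12 at C8, the usual site for 5,7-dialkoxyflavones, to give 5,7-bis(benzyloxy)-2-[3-(benzyloxy)-4-methoxyphenyl]-8-iodo-4H-chromen-4-one F2. Chloride 3 is converted with Zn dust and LiCl in THF into [4-(benzyloxy)benzyl]zinc chloride F3. Negishi coupling of F2 with F3 (Pd(OAc)2 2 mol %, SPhos 4 mol %, THF, 25 to 50 °C) gives 14.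

Step 1 may suffer over-alkylation or C-benzylation of the very electron-rich phloroglucinaldehyde, which would lower the yield of the dibenzyl ether. The fallback sets out from 1 and comes back at 2. It replaces selective partial protection with exhaustive protection followed by chelation-directed deprotection. Compound 1 is fully benzylated (BnBr 4 equiv, K2CO3, DMF, 70 °C) to 2,4,6-tris(benzyloxy)benzaldehyde F4. BCl3 (1.05 equiv, CH2Cl2, −78 °C, aqueous work-up) then binds the aldehyde oxygen and one ortho ether oxygen and cleaves just that benzyl group. The resulting boron chelate protects against a second cleavage, and hydrolysis gives 2.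

Step 7 may over-reduce C2=C3 to the flavanone, or stall because the partly deprotected material is poorly soluble. The fallback sets out from 13's successor 14 and comes back at 15 with no reductant present. Compound 14 is treated with BCl3 (8 equiv) and pentamethylbenzene (12 equiv) in CH2Cl2 at −78 °C, followed by an aqueous quench. This is a Lewis-acid debenzylation with a non-basic cation scavenger. At −78 °C the aryl methyl ether and the C8 benzyl group are left alone and C2=C3 cannot be touched (no new compound, F0).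

**Further compounds**
F1 | step 6 | 1-[2,4-bis(benzyloxy)-6-hydroxyphenyl]-3-[3-(benzyloxy)-4-methoxyphenyl]prop-2-yn-1-one | COc1ccc(C#CC(=O)c2c(O)cc(OCc3ccccc3)cc2OCc2ccccc2)cc1OCc1ccccc1
F2 | step 6 | 5,7-bis(benzyloxy)-2-[3-(benzyloxy)-4-methoxyphenyl]-8-iodo-4H-chromen-4-one | COc1ccc(-c2cc(=O)c3c(OCc4ccccc4)cc(OCc4ccccc4)c(I)c3o2)cc1OCc1ccccc1
F3 | step 6 | [4-(benzyloxy)benzyl]zinc chloride | Cl[Zn]Cc1ccc(OCc2ccccc2)cc1
F4 | step 1 | 2,4,6-tris(benzyloxy)benzaldehyde | O=Cc1c(OCc2ccccc2)cc(OCc2ccccc2)cc1OCc1ccccc1
F0 | step 7 | none | none
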